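**Retrosynthetic overview**
- Last operation: global O-debenzylation of the heptabenzyl ether of the target; all seven phenols travel as benzyl ethers.
- Key disconnection: ring C is opened at C2–C3 and at C4–C4a. This gives an aryl benzyl ether (ring A–O1–C2H2–ring B) and O-galloyl glycolaldehyde (C3–C4, ester already on O3). Forward, DDQ turns O1–C2H2 into an oxocarbenium ion, a chiral enamine of the aldehyde adds (C2–C3), and the aldehyde carbon then closes onto ring A (C4–C4a).
- Enabling feature: C2 sits between O1 and the para-oxygenated ring B, so hydride loss is easy and the cation is stabilised. The two ring A carbons ortho to O1 are equivalent and activated by O1, O5 and O7, so C4a is a strong nucleophile with no regiochemical choice. The 3-O-galloyl group next to C4 steers the C4–OH cis through a dioxolanylium ion.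
- Ring order: rings A, B and the galloyl ring are bought; ring C is the only ring made, in the key step.

Key step: step 4

Remark: the four starting materials (3,5-bis(benzyloxy)phenol, 3,4-bis(benzyloxy)benzyl chloride, 3,4,5-tris(benzyloxy)benzoic acid, 2,2-dimethoxyethanol) are assumed to be catalogue compounds.

Step 1
Reactants: 1 3,5-bis(benzyloxy)phenol; 2 1,2-bis(benzyloxy)-4-(chloromethyl)benzene
Product: 3 1,3-bis(benzyloxy)-5-{[3,4-bis(benzyloxy)phenyl]methoxy}benzene
Conditions: K2CO3, DMF, 60 °C
Reagents that add atoms: none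
Why: Williamson ether synthesis, in which the potassium phenoxide of 1 displaces the benzylic chloride of 2 at oxygen (O-alkylation is favoured in DMF); no stereocentre is formed.

Step 2
Reactants: 4 3,4,5-tris(benzyloxy)benzoic acid; 5 2,2-dimethoxyethanol
Product: 6 2,2-dimethoxyethyl 3,4,5-tris(benzyloxy)benzoate
Conditions: DCC, DMAP (cat.), CH2Cl2, 0 °C to rt
Reagents that add atoms: none
Why: Steglich esterification, in which DCC activates the acid as the O-acylisourea and DMAP passes the acyl group to the primary alcohol of 5; no stereocentre is formed.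

Step 3
Reactants: 6 2,2-dimethoxyethyl 3,4,5-tris(benzyloxy)benzoate
Product: 7 2-oxoethyl 3,4,5-tris(benzyloxy)benzoate
Conditions: CF3CO2H–H2O–CH2Cl2 (5:1:10), 0 °C to rt; toluene azeotrope, used at once
Reagents that add atoms: water, O
Why: Acid-catalysed acetal hydrolysis through the methoxy-oxocarbenium ion frees the aldehyde, while the aryl ester and the benzyl ethers should tolerate cold aqueous CF3CO2H; no stereocentre is formed.

Step 4
Reactants: 3 1,3-bis(benzyloxy)-5-{[3,4-bis(benzyloxy)phenyl]methoxy}benzene; 7 2-oxoethyl 3,4,5-tris(benzyloxy)benzoate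
Product: 12 (2R,3S,4S)-5,7-bis(benzyloxy)-2-[3,4-bis(benzyloxy)phenyl]-4-hydroxychroman-3-yl 3,4,5-tris(benzyloxy)benzoate, via oxocarbenium ion 8 (not isolated), via enamine 9 (not isolated), via aldehyde 10 (not isolated), via dioxolanylium ion 11 (not isolated)
Conditions: DDQ (1.05 equiv), CH2Cl2, 0 °C to rt until DDQ is consumed; then −30 °C: 7 (1.5 equiv), (S)-2-{diphenyl[(tert-butyldimethylsilyl)oxy]methyl}pyrrolidine (30 mol %), CF3CO2H (30 mol %); then CF3CO2H (0.5 equiv), 0 °C; pH 5 NaOAc/AcOH buffer work-up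
Reagents that add atoms: none
Why: Proposed new method: DDQ removes hydride from the O1–CH2 group of 3 to give the (E)-O-aryl oxocarbenium ion 8, the (E)-enamine 9 formed from 7 and the amine adds through C3 to C2, the iminium ion is hydrolysed by the water released on enamine formation to the anti aldehyde 10, and the acid then drives Friedel–Crafts attack of the ring A carbon ortho to O1 on the formyl carbon; the closest known reactions are the amine-catalysed enantioselective oxidative coupling of benzylic ethers with aldehydes through DDQ-derived oxocarbenium ions and the oxa-Povarov annulation of aryl oxocarbenium ions with alkenes, which are merged here into one formal [4+2] event. Ring C closes by 6-exo-trig attack of C4a on the protonated C4 aldehyde through a chair in which ring B and the galloyloxy group are equatorial. C3 is set by the (S)-configured catalyst, whose diphenyl(silyloxy)methyl group covers one face of the s-trans (E)-enamine so that C2 bonds to the Re face of C3 (O > C4 > H), the sense known for (S)-prolinol silyl ether α-functionalisation of aldehydes. C2 is set relative to C3 in an open antiperiplanar transition state (C2–H towards the pyrrolidine C5 methylene, ring B between C4 and the ester oxygen, O1 away from the developing iminium ion), which gives the 2,3-anti, that is 2,3-trans, adduct, and reversible addition of the stabilised cation should drain the mixture through this diastereomer because only it cyclises through the all-equatorial chair. C4 is set under thermodynamic control, since the 2,4,6-trioxygenated benzylic C4–O bond ionises reversibly in the acidic medium and the cation is captured by the galloyl carbonyl only as the cis-fused dioxolanylium ion 11, whose hydrolysis gives the 3,4-cis hydroxy ester with the acyl group on the equatorial O3 (a 4-O-ester would re-ionise, and the pseudo-axial 4-OH avoids the peri 5-benzyloxy group), the neighbouring-group logic of the Woodward cis-hydroxylation. The step needs hydride abstraction at O1–CH2 only (secured by the para-benzyloxy group of ring B; the phenyl-only benzyl ethers react far more slowly), ring closure on ring A and not on ring B (ring A is activated by O1, O5 and O7 and its two positions ortho to O1 are equivalent, so no regioisomer can form) and no contact between DDQ and the enamine (secured by finishing the oxidation before 7 and the amine are added).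

Step 5
Reactants: 12 (2R,3S,4S)-5,7-bis(benzyloxy)-2-[3,4-bis(benzyloxy)phenyl]-4-hydroxychroman-3-yl 3,4,5-tris(benzyloxy)benzoate
Product: 13 (2R,3S,4S)-2-(3,4-dihydroxyphenyl)-4,5,7-trihydroxychroman-3-yl 3,4,5-trihydroxybenzoate
Conditions: H2 (1 atm), Pd(OH)2/C, THF–EtOAc (1:1), rt; filtration, Sephadex LH-20
Reagents that add atoms: none
Why: Hydrogenolysis of the seven aryl benzyl ethers under neutral conditions avoids base (acyl migration from O3 to O4) and acid (ionisation at C4), the secondary C4 alcohol should be cleaved much more slowly than the O-benzyl groups, and the three stereocentres are not touched.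

**Compound list**
1 | 3,5-bis(benzyloxy)phenol | Oc1cc(OCc2ccccc2)cc(OCc2ccccc2)c1 | starting material
2 | 1,2-bis(benzyloxy)-4-(chloromethyl)benzene | ClCc1ccc(OCc2ccccc2)c(OCc2ccccc2)c1 | starting material
3 | 1,3-bis(benzyloxy)-5-{[3,4-bis(benzyloxy)phenyl]methoxy}benzene | C(Oc1cc(OCc2ccccc2)cc(OCc2ccccc2)c1)c1ccc(OCc2ccccc2)c(OCc2ccccc2)c1 | intermediate
4 | 3,4,5-tris(benzyloxy)benzoic acid | O=C(O)c1cc(OCc2ccccc2)c(OCc2ccccc2)c(OCc2ccccc2)c1 | starting material
5 | 2,2-dimethoxyethanol | OCC(OC)OC | starting material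
6 | 2,2-dimethoxyethyl 3,4,5-tris(benzyloxy)benzoate | COC(COC(=O)c1cc(OCc2ccccc2)c(OCc2ccccc2)c(OCc2ccccc2)c1)OC | intermediate
7 | 2-oxoethyl 3,4,5-tris(benzyloxy)benzoate | O=CCOC(=O)c1cc(OCc2ccccc2)c(OCc2ccccc2)c(OCc2ccccc2)c1 | intermediate
8 | (E)-[3,5-bis(benzyloxy)phenyl][3,4-bis(benzyloxy)benzylidene]oxonium 2,3-dichloro-5,6-dicyano-4-hydroxyphenolate | c1ccccc1COc1cc(OCc2ccccc2)cc(c1)/[O+]=C/c1ccc(OCc2ccccc2)c(OCc2ccccc2)c1.[O-]c1c(Cl)c(Cl)c(O)c(C#N)c1C#N | intermediate
9 | (E)-2-[(2S)-2-{[tert-butyl(dimethyl)silyl]oxy(diphenyl)methyl}pyrrolidin-1-yl]ethenyl 3,4,5-tris(benzyloxy)benzoate | O=C(O/C=C/N1CCC[C@H]1C(O[Si](C)(C)C(C)(C)C)(c1ccccc1)c1ccccc1)c1cc(OCc2ccccc2)c(OCc2ccccc2)c(OCc2ccccc2)c1 | intermediate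
10 | (1R,2R)-1-[3,5-bis(benzyloxy)phenoxy]-1-[3,4-bis(benzyloxy)phenyl]-3-oxopropan-2-yl 3,4,5-tris(benzyloxy)benzoate (anti aldehyde) | O=C(O[C@@H](C=O)[C@@H](c1ccc(OCc2ccccc2)c(OCc2ccccc2)c1)Oc1cc(OCc2ccccc2)cc(OCc2ccccc2)c1)c1cc(OCc2ccccc2)c(OCc2ccccc2)c(OCc2ccccc2)c1 | intermediate
11 | 7,9-bis(benzyloxy)-4-[3,4-bis(benzyloxy)phenyl]-2-[3,4,5-tris(benzyloxy)phenyl]-3a,9b-dihydro-4H-[1,3]dioxolo[4,5-c]chromen-2-ylium 2,3-dichloro-5,6-dicyano-4-hydroxyphenolate (cis ring fusion; ring stereocentres arranged as C2, C3 and C4 of 12) | [O+]9=C(O[C@@H]1[C@@H](c2ccc(OCc3ccccc3)c(OCc3ccccc3)c2)Oc2cc(OCc3ccccc3)cc(OCc3ccccc3)c2[C@@H]19)c1cc(OCc2ccccc2)c(OCc2ccccc2)c(OCc2ccccc2)c1.[O-]c1c(Cl)c(Cl)c(O)c(C#N)c1C#N | intermediate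
12 | (2R,3S,4S)-5,7-bis(benzyloxy)-2-[3,4-bis(benzyloxy)phenyl]-4-hydroxychroman-3-yl 3,4,5-tris(benzyloxy)benzoate | O=C(O[C@@H]1[C@@H](c2ccc(OCc3ccccc3)c(OCc3ccccc3)c2)Oc2cc(OCc3ccccc3)cc(OCc3ccccc3)c2[C@@H]1O)c1cc(OCc2ccccc2)c(OCc2ccccc2)c(OCc2ccccc2)c1 | intermediate
13 | (2R,3S,4S)-2-(3,4-dihydroxyphenyl)-4,5,7-trihydroxychroman-3-yl 3,4,5-trihydroxybenzoate (2,3-trans-3,4-cis) | O=C(O[C@@H]1[C@@H](c2ccc(O)c(O)c2)Oc2cc(O)cc(O)c2[C@@H]1O)c1cc(O)c(O)c(O)c1 | target

**Count**
Total steps: 5. Longest linear sequence: 4 steps (steps 2, 3, 4 and 5, from 4).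

**Three steps most likely to fail**

1. Step 4 (proposed new method). Four processes could defeat it:
   - loss of the aryloxy group at the oxocarbenium stage, either by hydrolysis with the water of enamine formation or by amine attack at C2 and expulsion of the phenoxide;
   - too little anti selectivity in the C2–C3 bond formation;
   - β-elimination of the aryloxide from 10 through its enamine before ring closure;
   - acyl migration or loss while 11 is opened.

   Fallback, known chemistry, setting out from 7 (with 3) and coming back at 10: Pinnick oxidation of 7 (NaClO2, NaH2PO4, 2-methylbut-2-ene, t-BuOH/H2O) gives {[3,4,5-tris(benzyloxy)benzoyl]oxy}acetic acid F1. Coupling with commercial (S)-4-isopropyl-1,3-thiazolidine-2-thione (DCC, DMAP) gives 2-oxo-2-[(4S)-4-(propan-2-yl)-2-sulfanylidene-1,3-thiazolidin-3-yl]ethyl 3,4,5-tris(benzyloxy)benzoate F2. Separately, 3 is oxidised with DDQ in CH2Cl2 containing methanol and 2,6-lutidine to racemic 1,3-bis(benzyloxy)-5-{[3,4-bis(benzyloxy)phenyl](methoxy)methoxy}benzene F3. The chlorotitanium enolate of F2 (TiCl4, i-Pr2NEt, CH2Cl2, −78 °C) is added to F3 activated with SnCl4, which binds the more basic methoxy oxygen. Addition of such chelated (Z)-enolates to acetal-derived oxocarbenium ions is a known anti-selective reaction in which the electrophile enters opposite the isopropyl group. It should give (1R,2R)-1-[3,5-bis(benzyloxy)phenoxy]-1-[3,4-bis(benzyloxy)phenyl]-3-oxo-3-[(4S)-4-(propan-2-yl)-2-sulfanylidene-1,3-thiazolidin-3-yl]propan-2-yl 3,4,5-tris(benzyloxy)benzoate F4, with both new centres as in the main route. iBu2AlH (CH2Cl2, −78 °C) should then reduce the N-acyl thiazolidinethione selectively to the aldehyde, which is 10, now isolated, and release the auxiliary. Compound 10 is closed to 12 with CF3CO2H in CH2Cl2 at 0 °C, as in the last stage of step 4.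

2. Step 5. The benzylic C4–O bond could be cleaved by hydrogenolysis, C4 could ionise on the catalyst surface and oligomerise, or the galloyl group could migrate.

   Fallback, setting out from 12 and coming back at 13: the C4 alcohol is masked before hydrogenolysis. Et3SiOTf and 2,6-lutidine (CH2Cl2, −78 °C) give the 4-O-triethylsilyl ether of 12, F5. Hydrogenolysis (H2, Pd(OH)2/C, THF–EtOAc) gives the 4-O-triethylsilyl ether of 13, F6; the bulky, non-acidic silyl ether should keep C4 off the catalyst. HF·pyridine buffered with pyridine (THF, 0 °C) then removes the silyl group to give 13.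

3. Step 3. Hydrolysis could be slow because the oxocarbenium ion is destabilised by the neighbouring acyloxy group, long acid exposure could remove or shift benzyl groups, and 7 could hydrate or self-condense.

   Fallback, setting out from 4 and coming back at 7: esterification of 4 with an excess of ethylene glycol (DCC, DMAP) gives 2-hydroxyethyl 3,4,5-tris(benzyloxy)benzoate F7. Dess–Martin periodinane (NaHCO3, CH2Cl2) oxidises the primary alcohol to 7 under anhydrous, non-acidic conditions.

**Further compounds**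
F1 | step 4 | {[3,4,5-tris(benzyloxy)benzoyl]oxy}acetic acid | OC(=O)COC(=O)c1cc(OCc2ccccc2)c(OCc2ccccc2)c(OCc2ccccc2)c1
F2 | step 4 | 2-oxo-2-[(4S)-4-(propan-2-yl)-2-sulfanylidene-1,3-thiazolidin-3-yl]ethyl 3,4,5-tris(benzyloxy)benzoate | CC(C)[C@H]1CSC(=S)N1C(=O)COC(=O)c1cc(OCc2ccccc2)c(OCc2ccccc2)c(OCc2ccccc2)c1
F3 | step 4 | rac-1,3-bis(benzyloxy)-5-{[3,4-bis(benzyloxy)phenyl](methoxy)methoxy}benzene | COC(Oc1cc(OCc2ccccc2)cc(OCc2ccccc2)c1)c1ccc(OCc2ccccc2)c(OCc2ccccc2)c1
F4 | step 4 | (1R,2R)-1-[3,5-bis(benzyloxy)phenoxy]-1-[3,4-bis(benzyloxy)phenyl]-3-oxo-3-[(4S)-4-(propan-2-yl)-2-sulfanylidene-1,3-thiazolidin-3-yl]propan-2-yl 3,4,5-tris(benzyloxy)benzoate | O=C(O[C@@H](C(=O)N1C(=S)SC[C@@H]1C(C)C)[C@@H](c1ccc(OCc2ccccc2)c(OCc2ccccc2)c1)Oc1cc(OCc2ccccc2)cc(OCc2ccccc2)c1)c1cc(OCc2ccccc2)c(OCc2ccccc2)c(OCc2ccccc2)c1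
F5 | step 5 | 4-O-triethylsilyl ether of 12 (same spatial arrangement; the CIP label at C3 becomes R) | O=C(O[C@@H]1[C@@H](c2ccc(OCc3ccccc3)c(OCc3ccccc3)c2)Oc2cc(OCc3ccccc3)cc(OCc3ccccc3)c2[C@@H]1O[Si](CC)(CC)CC)c1cc(OCc2ccccc2)c(OCc2ccccc2)c(OCc2ccccc2)c1
F6 | step 5 | 4-O-triethylsilyl ether of 13 (same spatial arrangement) | O=C(O[C@@H]1[C@@H](c2ccc(O)c(O)c2)Oc2cc(O)cc(O)c2[C@@H]1O[Si](CC)(CC)CC)c1cc(O)c(O)c(O)c1
F7 | step 3 | 2-hydroxyethyl 3,4,5-tris(benzyloxy)benzoate | OCCOC(=O)c1cc(OCc2ccccc2)c(OCc2ccccc2)c(OCc2ccccc2)c1
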